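**Plan**
- Cuts, in retrosynthetic order: the three phenol acetals; then C2–C3 and C4–C4a of ring C together; then C3–C4 (acyl anion plus Weinreb amide); then O1–C2 (phenol alkylation); then the aryl–prenyl bonds at C6 and C8 (Claisen rearrangement, then metathesis).
- Enabling feature: C3(OH)–C4(=O) is an α-ketol inside six-membered ring C. Its ring-contracted isomer has C2 on C4 and is a 3-aroyl-2,3-dihydrobenzofuran-3-ol. This isomer forms when ring-A carbon C4a adds to the C4 carbonyl of the open diketone O1–C2H2–C4(=O)–C3(=O)–ring B, and a 1,2-shift of C2 from C4 to C3 then gives ring C.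
- Forward order: substituents of ring A, then O1–C2, then C3–C4, then the five-membered ring and its enlargement to ring C in one flask, then deprotection.
- Helpers: the bromine at C4a first blocks that carbon so that the double Claisen rearrangement can only fill C6 and C8, and later becomes the boronate. A dithiane masks C3. Fluoride-labile, base-stable TOM acetals protect the phenols.
- Stereochemistry: the only stereocentre, C3 (R), comes from a chiral bisphosphine–rhodium catalyst. The catalyst sets the carbinol centre of the five-membered intermediate, and the suprafacial shift carries it to C3.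

Key step: step 11

Numbering and abbreviations: flavonoid numbering is used (O1, C2, C3, C4, C4a, C5–C8, C8a; primed numbers for ring B). Prenyl = 3-methylbut-2-en-1-yl. TOM = (triisopropylsiloxy)methyl, and TOM-oxy = OCH2OSi(i-Pr)3. Bpin = pinacolboryl.
Assumption: (R)-DIFLUORPHOS is written as the ligand that gives (R)-21; if the sense of induction is the reverse, its antipode is used.

**Step 1**
Reactants: 1 4-bromoresorcinol; 2 allyl bromide
Product: 3 1-bromo-2,4-bis(allyloxy)benzene
Conditions: K2CO3 (2.5 equiv), acetone, reflux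
Reagents that add atoms: allyl bromide 2, C=CCBr
Why: Williamson ether synthesis of both phenols with a reactive allylic halide under carbonate conditions that leave the aryl bromide untouched.

**Step 2**
Reactants: 3 1-bromo-2,4-bis(allyloxy)benzene
Product: 4 2,6-diallyl-4-bromobenzene-1,3-diol
Conditions: N,N-diethylaniline, 200 °C, sealed tube, argon
Reagents that add atoms: none
Why: Double aromatic Claisen rearrangement in which the bromine blocks one ortho position of O1 and the para position of O7, so whichever allyl group moves first, the [3,3] shifts (with a Cope relay if C8 is already filled) can end only at C6 and C8.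

**Step 3**
Reactants: 4 2,6-diallyl-4-bromobenzene-1,3-diol; 5 2-methylbut-2-ene
Product: 6 4-bromo-2,6-diprenylbenzene-1,3-diol
Conditions: second-generation Grubbs catalyst (H2IMes)(PCy3)Cl2Ru=CHPh (5 mol %), 2-methylbut-2-ene (excess), CH2Cl2, 40 °C
Reagents that add atoms: 2-methylbut-2-ene 5, CC=C(C)C
Why: Olefin cross metathesis with an excess of a trisubstituted alkene caps each terminal allyl group as a prenyl group, a conversion well known for ortho-allylphenols, while propene escapes.

**Step 4**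
Reactants: 6 4-bromo-2,6-diprenylbenzene-1,3-diol; 7 2-chloro-N-methoxy-N-methylacetamide
Product: 8 2-(6-bromo-3-hydroxy-2,4-diprenylphenoxy)-N-methoxy-N-methylacetamide
Conditions: K2CO3 (1.05 equiv), 7 (1.0 equiv), DMF, rt
Reagents that add atoms: 2-chloro-N-methoxy-N-methylacetamide 7, CON(C)C(=O)CCl
Why: Williamson ether synthesis whose site selectivity comes from acidity and access, since O1–H (ortho to bromine) is roughly two pKa units more acidic and less shielded than O7–H (between two prenyl groups), so one equivalent of weak base delivers only the O1 phenoxide to the small α-chloroamide.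

**Step 5**
Reactants: 8 2-(6-bromo-3-hydroxy-2,4-diprenylphenoxy)-N-methoxy-N-methylacetamide; 9 (triisopropylsiloxy)methyl chloride
Product: 10 2-[6-bromo-2,4-diprenyl-3-(TOM-oxy)phenoxy]-N-methoxy-N-methylacetamide
Conditions: NaH (1.1 equiv), THF/DMF, 0 °C to rt
Reagents that add atoms: (triisopropylsiloxy)methyl chloride 9, ClCO[Si](C(C)C)(C(C)C)C(C)C
Why: Acetal-type O-alkylation of the hindered O7 phenoxide with a chloromethyl ether, chosen because the TOM group withstands the organolithium, palladium, periodinane and aqueous base steps yet falls to buffered fluoride at the end.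

**Step 6**
Reactants: 11 2,4-dihydroxybenzaldehyde; 12 propane-1,3-dithiol
Product: 13 4-(1,3-dithian-2-yl)benzene-1,3-diol
Conditions: BF3·OEt2 (0.3 equiv), THF, 0 °C to rt
Reagents that add atoms: propane-1,3-dithiol 12, SCCCS
Why: Lewis-acid-catalysed dithioacetalisation turns the aldehyde carbon (future C3) into a Corey–Seebach acyl anion equivalent, and running it on the free diphenol keeps acetals away from BF3.

**Step 7**
Reactants: 13 4-(1,3-dithian-2-yl)benzene-1,3-diol; 9 (triisopropylsiloxy)methyl chloride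
Product: 14 2-[2,4-bis(TOM-oxy)phenyl]-1,3-dithiane
Conditions: K2CO3 (3 equiv), 9 (2.4 equiv), acetone, rt
Reagents that add atoms: (triisopropylsiloxy)methyl chloride 9, ClCO[Si](C(C)C)(C(C)C)C(C)C
Why: Double O-alkylation with the chloromethyl ether under the carbonate conditions used for methoxymethyl ethers of phenols, the dithiane being inert.

**Step 8**
Reactants: 14 2-[2,4-bis(TOM-oxy)phenyl]-1,3-dithiane; 10 2-[6-bromo-2,4-diprenyl-3-(TOM-oxy)phenoxy]-N-methoxy-N-methylacetamide
Product: 16 2-[6-bromo-2,4-diprenyl-3-(TOM-oxy)phenoxy]-1-{2-[2,4-bis(TOM-oxy)phenyl]-1,3-dithian-2-yl}ethan-1-one, via lithiated dithiane 15 (not isolated)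
Conditions: 14 (1.1 equiv), n-BuLi (1.05 equiv), THF, −78 to −30 °C; then 10, −78 to −40 °C; then H2O
Reagents that add atoms: none
Why: Corey–Seebach umpolung in which the stabilised 2-aryl-2-lithiodithiane acylates at the Weinreb amide through a chelated tetrahedral adduct that prevents double addition, forms C3–C4 and is too weakly basic to exchange the aryl bromide.

**Step 9**
Reactants: 16 acyl dithiane bromide; 17 bis(pinacolato)diboron
Product: 18 2-[2,4-diprenyl-6-(Bpin)-3-(TOM-oxy)phenoxy]-1-{2-[2,4-bis(TOM-oxy)phenyl]-1,3-dithian-2-yl}ethan-1-one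
Conditions: Pd(dppf)Cl2 (5 mol %), KOAc (3 equiv), 1,4-dioxane, 90 °C
Reagents that add atoms: bis(pinacolato)diboron 17, CC1(C)OB(OC1(C)C)B1OC(C)(C)C(C)(C)O1
Why: Miyaura borylation converts the C4a bromide, its blocking duty done, into the nucleophilic handle under acetate conditions that neither enolise the ketone nor touch the prenyl, acetal or dithiane groups.

**Step 10**
Reactants: 18 boronate acyl dithiane; 19 water
Product: 20 3-[2,4-diprenyl-6-(Bpin)-3-(TOM-oxy)phenoxy]-1-[2,4-bis(TOM-oxy)phenyl]propane-1,2-dione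
Conditions: Dess–Martin periodinane (2.5 equiv), MeCN/CH2Cl2/H2O 8:1:1, rt
Reagents that add atoms: water 19, O
Why: Oxidative hydrolysis of the dithiane with Dess–Martin periodinane in wet acetonitrile is a known mild unmasking that spares trisubstituted alkenes, acetals and pinacol boronates and releases the C3 carbonyl.

**Step 11**
Reactants: 20 3-[2,4-diprenyl-6-(Bpin)-3-(TOM-oxy)phenoxy]-1-[2,4-bis(TOM-oxy)phenyl]propane-1,2-dione
Product: 22 (3R)-3-[2,4-bis(TOM-oxy)phenyl]-3-hydroxy-6,8-diprenyl-7-(TOM-oxy)chroman-4-one, via ring-contracted ketol 21 (not isolated)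
Conditions: [Rh(cod)OH]2 (2.5 mol %), (R)-DIFLUORPHOS (6 mol %), K3PO4 (2 equiv), 1,4-dioxane/H2O 10:1, 40 °C, then 70 °C in the same flask
Reagents that add atoms: none
Why: Proposed new method: the C4a–B bond is transmetalated to the hydroxo complex of monovalent rhodium, the arylrhodium adds to the nearer C4 carbonyl of the 1,2-diketone (C4–C4a formed) to give the tertiary α-ketol 21, and its alkoxide then undergoes an α-ketol (acyloin) 1,2-shift of the ring methylene C2 from C4 to the aroyl carbon C3 (C2–C3 formed, C2–C4 broken), after which water releases 22 and HO–Bpin. The closest known reaction types are the rhodium-catalysed enantioselective cyclisation of aryl pinacolboronates onto tethered α-aryloxy ketones to 2,3-dihydrobenzofuran-3-ols, the rhodium-catalysed arylation of 1,2-diketones, and the ring-enlarging α-ketol rearrangement of 1-acylcyclopentanols as in the D-homoannulation of 17-hydroxy-20-oxo steroids; only their merger in one flask is new. The first ring closes 5-exo-trig and ring C then arises by one-carbon ring expansion, which is downhill because dihydrobenzofuran strain is lost and a twisted ortho-substituted aroyl ketone is traded for a ring-locked ketone coplanar with ring A and conjugated to O1 (ortho) and O7 (para). The carbinol centre of 21 is set by the chiral bisphosphine on rhodium and is relayed to C3 because C2 migrates suprafacially in the transoid conformer (C4–O− anti to C3=O), which is favoured both by dipole repulsion in the aqueous potassium medium and by avoiding an eclipse of rings A and B, so (R)-21 maps onto (R)-22. Carbonyl selectivity (C4 over C3) follows from the five- versus six-membered transition state and from the electronic and steric deactivation of C3 by the 2,4-dioxygenated ring B. Migration selectivity (C2 over C4a) rests on reversibility, since aryl migration would give a non-conjugated chroman-3-one that can return to 21, while 22 is the thermodynamic sink.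

**Step 12**
Reactants: 22 (3R)-3-[2,4-bis(TOM-oxy)phenyl]-3-hydroxy-6,8-diprenyl-7-(TOM-oxy)chroman-4-one
Product: 23 (3R)-3-(2,4-dihydroxyphenyl)-3,7-dihydroxy-6,8-diprenylchroman-4-one (target)
Conditions: Bu4NF (4 equiv), AcOH (4 equiv), THF, 0 °C to rt
Reagents that add atoms: none
Why: Fluoride cleaves the three Si–O bonds and each aryl hemiformal collapses to the phenol and formaldehyde, while the acetic acid buffer keeps the medium near neutral so that the tertiary benzylic α-ketol neither dehydrates to the isoflavone nor rearranges and C3 stays (R).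

**Compound list**
1 | 4-bromoresorcinol (4-bromobenzene-1,3-diol) | Oc1ccc(Br)c(O)c1 | starting material
2 | allyl bromide | C=CCBr | starting material
3 | 1-bromo-2,4-bis(allyloxy)benzene | C=CCOc1ccc(Br)c(OCC=C)c1 | intermediate
4 | 2,6-diallyl-4-bromobenzene-1,3-diol | Oc1c(CC=C)cc(Br)c(O)c1CC=C | intermediate
5 | 2-methylbut-2-ene | CC=C(C)C | starting material
6 | 4-bromo-2,6-diprenylbenzene-1,3-diol | Oc1c(CC=C(C)C)cc(Br)c(O)c1CC=C(C)C | intermediate
7 | 2-chloro-N-methoxy-N-methylacetamide | CON(C)C(=O)CCl | starting material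
8 | 2-(6-bromo-3-hydroxy-2,4-diprenylphenoxy)-N-methoxy-N-methylacetamide | CON(C)C(=O)COc1c(Br)cc(CC=C(C)C)c(O)c1CC=C(C)C | intermediate
9 | (triisopropylsiloxy)methyl chloride (TOM-Cl) | ClCO[Si](C(C)C)(C(C)C)C(C)C | starting material
10 | 2-[6-bromo-2,4-diprenyl-3-(TOM-oxy)phenoxy]-N-methoxy-N-methylacetamide | CON(C)C(=O)COc1c(Br)cc(CC=C(C)C)c(OCO[Si](C(C)C)(C(C)C)C(C)C)c1CC=C(C)C | intermediate
11 | 2,4-dihydroxybenzaldehyde | O=Cc1ccc(O)cc1O | starting material
12 | propane-1,3-dithiol | SCCCS | starting material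
13 | 4-(1,3-dithian-2-yl)benzene-1,3-diol | Oc1ccc(C2SCCCS2)c(O)c1 | intermediate
14 | 2-[2,4-bis(TOM-oxy)phenyl]-1,3-dithiane | C1CSC(SC1)c1ccc(OCO[Si](C(C)C)(C(C)C)C(C)C)cc1OCO[Si](C(C)C)(C(C)C)C(C)C | intermediate
15 | 2-lithio-2-[2,4-bis(TOM-oxy)phenyl]-1,3-dithiane | [Li]C1(SCCCS1)c1ccc(OCO[Si](C(C)C)(C(C)C)C(C)C)cc1OCO[Si](C(C)C)(C(C)C)C(C)C | intermediate
16 | 2-[6-bromo-2,4-diprenyl-3-(TOM-oxy)phenoxy]-1-{2-[2,4-bis(TOM-oxy)phenyl]-1,3-dithian-2-yl}ethan-1-one | O=C(COc1c(Br)cc(CC=C(C)C)c(OCO[Si](C(C)C)(C(C)C)C(C)C)c1CC=C(C)C)C1(SCCCS1)c1ccc(OCO[Si](C(C)C)(C(C)C)C(C)C)cc1OCO[Si](C(C)C)(C(C)C)C(C)C | intermediate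
17 | bis(pinacolato)diboron | CC1(C)OB(OC1(C)C)B1OC(C)(C)C(C)(C)O1 | starting material
18 | 2-[2,4-diprenyl-6-(Bpin)-3-(TOM-oxy)phenoxy]-1-{2-[2,4-bis(TOM-oxy)phenyl]-1,3-dithian-2-yl}ethan-1-one | O=C(COc1c(B2OC(C)(C)C(C)(C)O2)cc(CC=C(C)C)c(OCO[Si](C(C)C)(C(C)C)C(C)C)c1CC=C(C)C)C1(SCCCS1)c1ccc(OCO[Si](C(C)C)(C(C)C)C(C)C)cc1OCO[Si](C(C)C)(C(C)C)C(C)C | intermediate
19 | water | O | starting material
20 | 3-[2,4-diprenyl-6-(Bpin)-3-(TOM-oxy)phenoxy]-1-[2,4-bis(TOM-oxy)phenyl]propane-1,2-dione | O=C(COc1c(B2OC(C)(C)C(C)(C)O2)cc(CC=C(C)C)c(OCO[Si](C(C)C)(C(C)C)C(C)C)c1CC=C(C)C)C(=O)c1ccc(OCO[Si](C(C)C)(C(C)C)C(C)C)cc1OCO[Si](C(C)C)(C(C)C)C(C)C | intermediate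
21 | (R)-[2,4-bis(TOM-oxy)phenyl][3-hydroxy-5,7-diprenyl-6-(TOM-oxy)-2,3-dihydrobenzofuran-3-yl]methanone | O[C@@]1(C(=O)c2ccc(OCO[Si](C(C)C)(C(C)C)C(C)C)cc2OCO[Si](C(C)C)(C(C)C)C(C)C)COc2c1cc(CC=C(C)C)c(OCO[Si](C(C)C)(C(C)C)C(C)C)c2CC=C(C)C | intermediate
22 | (3R)-3-[2,4-bis(TOM-oxy)phenyl]-3-hydroxy-6,8-diprenyl-7-(TOM-oxy)chroman-4-one | CC(C)=CCc1cc2c(c(CC=C(C)C)c1OCO[Si](C(C)C)(C(C)C)C(C)C)OC[C@](O)(c1ccc(OCO[Si](C(C)C)(C(C)C)C(C)C)cc1OCO[Si](C(C)C)(C(C)C)C(C)C)C2=O | intermediate
23 | (3R)-3-(2,4-dihydroxyphenyl)-3,7-dihydroxy-6,8-diprenylchroman-4-one | CC(C)=CCc1cc2c(c(CC=C(C)C)c1O)OC[C@](O)(c1ccc(O)cc1O)C2=O | target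

**Step count**
Total steps: 12. Longest linear sequence: 10 (steps 1–5 and 8–12).

**Steps most likely to fail**

1. **Step 11.**
   - What may go wrong: the electron-rich boronate may protodeboronate, or the diketone may undergo a hydroxide-induced benzilic acid rearrangement before arylation. The ketol shift may stall at 21. Part of the shift may also run through the cisoid conformer or through aryl migration, which would erode enantiopurity.
   - Fallback (known chemistry): it sets out from 10, with 1 and 9 supplying ring B, comes back at 22, and closes ring C at C3–C4 instead.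
     - Compound 1 is bis-alkylated with 9 (K2CO3, acetone) to 1-bromo-2,4-bis(TOM-oxy)benzene F1.
     - Bromine–lithium exchange (n-BuLi, THF, −78 °C) gives 2,4-bis(TOM-oxy)phenyllithium F2.
     - F2 acylates at Weinreb amide 10 to 2-[6-bromo-2,4-diprenyl-3-(TOM-oxy)phenoxy]-1-[2,4-bis(TOM-oxy)phenyl]ethan-1-one F3.
     - Palladium-catalysed reductive carbonylation (Pd(OAc)2, di(1-adamantyl)-n-butylphosphine, CO/H2, TMEDA, toluene, 100 °C) turns the bromide into 2-{2-[2,4-bis(TOM-oxy)phenyl]-2-oxoethoxy}-3,5-diprenyl-4-(TOM-oxy)benzaldehyde F4.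
     - An enantioselective intramolecular crossed aldehyde–ketone benzoin reaction then gives 22. It uses a chiral aminoindanol-derived triazolium carbene precursor (Et3N, toluene, rt), with the antipode chosen for (R).

2. **Step 10.**
   - What may go wrong: the periodinane may oxidise the C–B bond, or cleavage may stop short at the congested 2-acyl-2-aryl dithiane.
   - Fallback: it sets out from 18, comes back at 22, and reverses the order of events.
     - The rhodium-catalysed enantioselective arylation is run on 18, a plain α-aryloxy ketone and so the known substrate class, with the catalyst of step 11 at 40 °C. This gives (R)-3-{2-[2,4-bis(TOM-oxy)phenyl]-1,3-dithian-2-yl}-5,7-diprenyl-6-(TOM-oxy)-2,3-dihydrobenzofuran-3-ol F5.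
     - With boron gone, the dithiane is removed by alkylative hydrolysis (MeI, CaCO3, aqueous MeCN) to give 21, which is now isolated.
     - Compound 21 is rearranged on its own (K3PO4, 1,4-dioxane/H2O, 70 °C) to 22.

3. **Step 8.**
   - What may go wrong: a proton may transfer from the OCH2 group of the amide to the hindered carbanion, and acylation may be slow.
   - Fallback: it sets out from 10, comes back at 16, and replaces acylation by carbonyl addition and oxidation.
     - i-Bu2AlH (THF, −78 °C) reduces 10 to 2-[6-bromo-2,4-diprenyl-3-(TOM-oxy)phenoxy]acetaldehyde F6.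
     - Carbanion 15 adds to this more electrophilic carbonyl to give the racemic carbinol 2-[6-bromo-2,4-diprenyl-3-(TOM-oxy)phenoxy]-1-{2-[2,4-bis(TOM-oxy)phenyl]-1,3-dithian-2-yl}ethan-1-ol F7.
     - Parikh–Doering oxidation (SO3·pyridine, DMSO, Et3N), which spares the dithiane, gives 16.

**Further compounds**
F1 | step 11 | 1-bromo-2,4-bis(TOM-oxy)benzene | Brc1ccc(OCO[Si](C(C)C)(C(C)C)C(C)C)cc1OCO[Si](C(C)C)(C(C)C)C(C)C
F2 | step 11 | 2,4-bis(TOM-oxy)phenyllithium | [Li]c1ccc(OCO[Si](C(C)C)(C(C)C)C(C)C)cc1OCO[Si](C(C)C)(C(C)C)C(C)C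
F3 | step 11 | 2-[6-bromo-2,4-diprenyl-3-(TOM-oxy)phenoxy]-1-[2,4-bis(TOM-oxy)phenyl]ethan-1-one | O=C(COc1c(Br)cc(CC=C(C)C)c(OCO[Si](C(C)C)(C(C)C)C(C)C)c1CC=C(C)C)c1ccc(OCO[Si](C(C)C)(C(C)C)C(C)C)cc1OCO[Si](C(C)C)(C(C)C)C(C)C
F4 | step 11 | 2-{2-[2,4-bis(TOM-oxy)phenyl]-2-oxoethoxy}-3,5-diprenyl-4-(TOM-oxy)benzaldehyde | O=Cc1cc(CC=C(C)C)c(OCO[Si](C(C)C)(C(C)C)C(C)C)c(CC=C(C)C)c1OCC(=O)c1ccc(OCO[Si](C(C)C)(C(C)C)C(C)C)cc1OCO[Si](C(C)C)(C(C)C)C(C)C
F5 | step 10 | (R)-3-{2-[2,4-bis(TOM-oxy)phenyl]-1,3-dithian-2-yl}-5,7-diprenyl-6-(TOM-oxy)-2,3-dihydrobenzofuran-3-ol | O[C@@]1(C2(SCCCS2)c2ccc(OCO[Si](C(C)C)(C(C)C)C(C)C)cc2OCO[Si](C(C)C)(C(C)C)C(C)C)COc2c1cc(CC=C(C)C)c(OCO[Si](C(C)C)(C(C)C)C(C)C)c2CC=C(C)C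
F6 | step 8 | 2-[6-bromo-2,4-diprenyl-3-(TOM-oxy)phenoxy]acetaldehyde | O=CCOc1c(Br)cc(CC=C(C)C)c(OCO[Si](C(C)C)(C(C)C)C(C)C)c1CC=C(C)C
F7 | step 8 | 2-[6-bromo-2,4-diprenyl-3-(TOM-oxy)phenoxy]-1-{2-[2,4-bis(TOM-oxy)phenyl]-1,3-dithian-2-yl}ethan-1-ol (racemic) | OC(COc1c(Br)cc(CC=C(C)C)c(OCO[Si](C(C)C)(C(C)C)C(C)C)c1CC=C(C)C)C1(SCCCS1)c1ccc(OCO[Si](C(C)C)(C(C)C)C(C)C)cc1OCO[Si](C(C)C)(C(C)C)C(C)C
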